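The earlier runs and the new flask were generated by integration for an exercise; the scatter is artificial.

The closed, stirred vessel turns substrate into product through a round of catalyst intermediates. One earlier green run, at the same loading and lower concentration, shows the pace.

- green: substrate 0.085 M; reagent 1.2 equiv; free catalyst 0.5 mol%; run made earlier
- flask: substrate 0.17 M; reagent 1.20 equiv; free catalyst 0.5 mol%

- green (time / min: product / %, substrate / %): 2.50: 2.1, 97.8; 8.00: 5.9, 96.6; 15.0: 11.3, 87.7; 20.0: 16.3, 85.3; 30.0: 21.4, 79.0; 40.0: 27.5, 72.6; 50.0: 32.2, 68.9

(standard deviation of a reading: 1 percentage point)

- apparent order in free catalyst when 30% of the substrate are converted (percent change of the rate of making product for one percent more free catalyst charged)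
- apparent order in reagent when 30% of the substrate are converted (percent change of the rate of making product for one percent more reagent charged)

- steps thought possible: catalyst intermediate D -> spent catalyst; catalyst intermediate D -> free catalyst + product; substrate + catalyst intermediate A -> catalyst intermediate B; catalyst intermediate B -> catalyst intermediate C; reagent + free catalyst <-> catalyst intermediate A; catalyst intermediate C <-> released group + catalyst intermediate D
- no earlier run changes the charge of free catalyst; that part of a forecast is a guess
- no earlier run changes the charge of reagent; that part of a forecast is a guess

Two chemists dispute the catalyst order. The first holds that each catalyst step is linear in catalyst, so the rate at fixed conversion should nearly follow the charge. He reads the green run as leaving “little room for heavy deactivation or inhibition”. His forecast is 1.05 (0.9 to 1.35) for free catalyst and 0.45 (0 to 1.3) for reagent, where he says he guesses.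

The second chemist counts turnovers. At 30% conversion, [substrate] and [reagent] follow from the conversion, apart from what the catalyst holds bound, but the turnover number demanded goes down as the charge goes up: substrate converted per catalyst charged, 60.0. If a fixed share of catalyst is lost per product formed, catalyst deactivation follows this count and not the clock, and the order is one divided by the surviving share. On her reckoning, the forecast's order corresponds to a loss of 4.76% of the charge at this count. The green run's last gain, 32.2% less 21.4%, is uncertain by 13.1%; this is a judgement from the scatter and not a measured loss, but she takes a loss of that size, giving her own figure of 1.15.

The flask gives 1.2 for free catalyst and 0.37 for reagent.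

    catalyst intermediate D → spent catalyst (k = 0.0265 /min)
    catalyst intermediate D → free catalyst + product (k = 8.77 /min)
    substrate + catalyst intermediate A → catalyst intermediate B (k = 72.6 /M/min)
    catalyst intermediate B → catalyst intermediate C (k = 11.2 /min)
    reagent + free catalyst ⇌ catalyst intermediate A (K = 25.4 /M, k = 62.1 /M/min)
    catalyst intermediate C ⇌ released group + catalyst intermediate D (K = 0.480 M, k = 58.5 /min)

Per product formed, catalyst intermediate D gives 0.302% of a spent catalyst, so 60.0 turnovers cost 18.1% of the charge and the reckoned order is 1.22. With twice the free catalyst the simulated rate at 30% conversion changes by a factor of 2.22, and the reckoning at half the count gives 2.22. The first chemist's order of 1.05 has its region early: the reckoning gives it at a count of 15.8, which this flask reaches at 7.88% conversion. In the flask, spent catalyst stood at 15.4% after 0.400 h with substrate at 74.2%, and at 45.7% after 2.00 h with substrate at 24.0%. After 40.0 h, with substrate at 0%, it stood at 60.3%.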